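**Strategy.** The target is a symmetric trimer, so the plan rests on one building block, butyrylfilicinic acid, bridged twice through CH2 to butyrylphloroglucinol. Each outer ring is a 1,3,5-oxygenated cyclohexadienone that cannot aromatise because its CMe2 carbon sits between the ring C=O and a C–OH; the key step exploits this. Heating 3-ethoxy-4,4-dimethylcyclobutenone with an ynol ether carrying the butyryl group as a silyl enol ether opens the strained ring to a vinylketene; [2+2] addition, a second opening and 6π closure insert the alkyne between the carbonyl carbon and the ring CH. Thus the C(=O)–C(acyl) bond and the bond between the middle C–OH carbon and the carbon that later carries the CH2 bridge form in one operation.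

Key step: step 4

Remark: the target is achiral; all β-triketone rings are drawn in the enol tautomer of the target SMILES, and 2,4,6-trihydroxybutyrophenone is assumed to be a catalogue compound.

Step 1
Reactants: 1 isobutyryl chloride; 2 ethoxyacetylene
Product: 4 3-ethoxy-4,4-dimethylcyclobut-2-en-1-one, via dimethylketene 3 (not isolated)
Conditions: Et3N (1.3 equiv), 2 (1.5 equiv, solution in hexanes), Et2O, 0 °C to 35 °C, 16 h; filter, distil
Reagents that add atoms: none
Why: Et3N dehydrochlorinates 1 to dimethylketene 3, which undergoes the thermal [2+2] ketene–alkyne cycloaddition with the ynol ether, the electrophilic ketene carbonyl carbon bonding to the nucleophilic CH carbon β to the ethoxy oxygen, so that the 3-ethoxy-4,4-dimethyl regioisomer should result (no stereocentre).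

Step 2
Reactants: 2 ethoxyacetylene; 5 N-methoxy-N-methylbutanamide
Product: 7 1-ethoxyhex-1-yn-3-one, via lithium ethoxyacetylide 6 (not isolated)
Conditions: n-BuLi (1.05 equiv), THF, −78 °C, 30 min; then 5, −78 to −20 °C; cold aq. NH4Cl quench, rapid extraction
Reagents that add atoms: none
Why: Weinreb ketone synthesis, in which the acetylide 6 acylates the N-methoxy-N-methylamide once only, and the cold near-neutral quench should spare the hydration-prone ynol ether.

Step 3
Reactants: 7 1-ethoxyhex-1-yn-3-one
Product: 9 tert-butyl{[(3Z)-1-ethoxyhex-3-en-1-yn-3-yl]oxy}dimethylsilane, via potassium enolate 8 (not isolated)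
Conditions: KN(SiMe3)2 (1.1 equiv), THF, −78 °C, 30 min; TBSCl (1.2 equiv), THF–DMPU, −78 to 0 °C; pentane, filter, bulb-to-bulb distillation
Reagents that add atoms: tert-butyldimethylsilyl chloride, CC(C)(C)[Si](C)(C)Cl
Why: Kinetic enolisation at the only α-CH2 and O-silylation of the potassium enolate (silyl enol ether formation) turn the electron-poor ynone into an electron-rich ynol ether with the butyryl group masked; the Z geometry drawn is the expected major one and is erased later on hydrolysis.

Step 4
Reactants: 4 3-ethoxy-4,4-dimethylcyclobut-2-en-1-one; 9 tert-butyl{[(3Z)-1-ethoxyhex-3-en-1-yn-3-yl]oxy}dimethylsilane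
Product: 14 butyrylfilicinic acid (2-butanoyl-3,5-dihydroxy-6,6-dimethylcyclohexa-2,4-dien-1-one), via vinylketene 10 (not isolated), via alkenylcyclobutenone 11 (not isolated), via dienylketene 12 (not isolated), via silyloxybutenyl dienone 13 (not isolated)
Conditions: 4 (1.0 equiv), 9 (1.3 equiv), toluene, 80 °C, 24 h, then 110 °C, 2 h (sealed tube, Ar); evaporate; THF–2 M aq. HCl (2:1), 40 °C, 6 h
Reagents that add atoms: water, O
Why: This is a Danheiser benzannulation (cyclobutenone plus heteroatom-substituted alkyne) in its cyclohexadienone-forming version: strain release opens 4 by reversible 4π electrocyclic cleavage of the C(=O)–CMe2 bond to vinylketene 10, whose ketene C=C adds the ynol ether 9 in a regioselective [2+2] cycloaddition to the four-membered ring of 11, forming the bond from the ring carbonyl carbon to the alkyne carbon that carries the masked butyryl group and the bond from the ketene α-CH carbon to the alkyne C–OEt carbon. A second 4π opening of 11 breaks the old C(=O)–CH bond to give dienylketene 12, and thermal disrotatory 6π electrocyclisation re-forms the C(=O)–CMe2 bond and closes the six-membered ring as 13, so that in net terms the two alkyne carbons are inserted between the carbonyl carbon and the CH carbon of 4. The regiochemistry needed is secured by polarity, since the ketene carbonyl carbon is the electrophile and the alkyne carbon β to the ethoxy oxygen is the nucleophile, and the ynol ether π bond is far more ketenophilic than the silyl enol ether double bond. Because the former C4 of the cyclobutenone is quaternary, 13 cannot tautomerise to a phenol, so the 6,6-dimethyl dienone with the 1,3,5-oxygen pattern is kept and the acyl-bearing carbon and the free CH carbon are fixed in their final positions. The only stereocentre on the way (the ring CH of 11) is transient and the product is achiral, while an unproductive geometry of 12 is corrected by the reversibility of the ring openings. Aqueous HCl then hydrolyses the silyl enol ether to the butyryl ketone and both vinylogous ethyl esters to the enols, which should give 14.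

Step 5
Reactants: 14 butyrylfilicinic acid; 15 Eschenmoser's salt (N,N-dimethylmethyleneiminium iodide); 16 2,4,6-trihydroxybutyrophenone
Product: 20 filixic acid BBB (target), via Mannich base 17 (not isolated), via methylene trione 18 (not isolated), via mono-adduct 19 (not isolated)
Conditions: 14 (2.1 equiv), 15 (2.1 equiv), NaOAc (2.2 equiv), MeCN, 0 °C to rt, 2 h; then 16 (1.0 equiv), 70 °C, 12 h, Ar; dilute aq. citric acid work-up
Reagents that add atoms: none
Why: Mannich reaction at the only ring CH of 14 gives 17, which on warming loses dimethylamine to the methylene trione 18 (a quinone-methide-type Michael acceptor) that is trapped by C3 and then, through 19, by C5 of the phloroglucinol ring of 16 (Friedel–Crafts-type conjugate addition); since 14 is consumed before 16 is added and 16 has only two free ring positions, the 2:1 trimer should be the end point, and no stereocentre is formed.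

**Compound list**

1 | isobutyryl chloride (2-methylpropanoyl chloride) | CC(C)C(=O)Cl | starting material
2 | ethoxyacetylene (ethoxyethyne) | CCOC#C | starting material
3 | dimethylketene (2-methylprop-1-en-1-one) | CC(C)=C=O | intermediate
4 | 3-ethoxy-4,4-dimethylcyclobut-2-en-1-one | CCOC1=CC(=O)C1(C)C | intermediate
5 | N-methoxy-N-methylbutanamide | CCCC(=O)N(C)OC | starting material
6 | lithium ethoxyacetylide | [Li]C#COCC | intermediate
7 | 1-ethoxyhex-1-yn-3-one | CCCC(=O)C#COCC | intermediate
8 | potassium (3Z)-1-ethoxyhex-3-en-1-yn-3-olate | CCOC#C/C([O-])=C/CC.[K+] | intermediate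
9 | tert-butyl{[(3Z)-1-ethoxyhex-3-en-1-yn-3-yl]oxy}dimethylsilane | CCOC#C/C(O[Si](C)(C)C(C)(C)C)=C/CC | intermediate
10 | 3-ethoxy-4-methylpenta-1,3-dien-1-one (vinylketene) | CCOC(C=C=O)=C(C)C | intermediate
11 | 2-[(1Z)-1-(tert-butyldimethylsilyloxy)but-1-enyl]-3-ethoxy-4-(1-ethoxy-2-methylprop-1-enyl)cyclobut-2-en-1-one (racemic, transient) | CCOC1=C(/C(O[Si](C)(C)C(C)(C)C)=C/CC)C(=O)C1C(OCC)=C(C)C | intermediate
12 | (3E)-2-[(1Z)-1-(tert-butyldimethylsilyloxy)but-1-enyl]-3,5-diethoxy-6-methylhepta-1,3,5-trien-1-one (dienylketene) | O=C=C(/C(O[Si](C)(C)C(C)(C)C)=C/CC)/C(OCC)=C\C(OCC)=C(C)C | intermediate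
13 | 2-[(1Z)-1-(tert-butyldimethylsilyloxy)but-1-enyl]-3,5-diethoxy-6,6-dimethylcyclohexa-2,4-dien-1-one | CCOC1=CC(OCC)=C(/C(O[Si](C)(C)C(C)(C)C)=C/CC)C(=O)C1(C)C | intermediate
14 | butyrylfilicinic acid (2-butanoyl-3,5-dihydroxy-6,6-dimethylcyclohexa-2,4-dien-1-one) | CCCC(=O)C1=C(O)C=C(O)C(C)(C)C1=O | intermediate
15 | Eschenmoser's salt (N,N-dimethylmethyleneiminium iodide) | C[N+](C)=C.[I-] | starting material
16 | 2,4,6-trihydroxybutyrophenone (butyrylphloroglucinol) | CCCC(=O)c1c(O)cc(O)cc1O | starting material
17 | 2-butanoyl-4-[(dimethylamino)methyl]-3,5-dihydroxy-6,6-dimethylcyclohexa-2,4-dien-1-one (Mannich base) | CCCC(=O)C1=C(O)C(CN(C)C)=C(O)C(C)(C)C1=O | intermediate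
18 | 2-butanoyl-3-hydroxy-6,6-dimethyl-4-methylidenecyclohex-2-ene-1,5-dione (methylene trione) | CCCC(=O)C1=C(O)C(=C)C(=O)C(C)(C)C1=O | intermediate
19 | 2-butanoyl-4-[(3-butanoyl-2,4,6-trihydroxyphenyl)methyl]-3,5-dihydroxy-6,6-dimethylcyclohexa-2,4-dien-1-one (mono-adduct) | CCCC(=O)C1=C(O)C(Cc2c(O)cc(O)c(C(=O)CCC)c2O)=C(O)C(C)(C)C1=O | intermediate
20 | filixic acid BBB: 2,4,6-trihydroxybutyrophenone whose C3 and C5 each carry, through a CH2 bridge, C4 of a 2-butanoyl-3,5-dihydroxy-6,6-dimethylcyclohexa-2,4-dien-1-one ring | CCCC(=O)C1=C(O)C(Cc2c(O)c(CC3=C(O)C(C)(C)C(=O)C(C(=O)CCC)=C3O)c(O)c(C(=O)CCC)c2O)=C(O)C(C)(C)C1=O | target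

**Count.** Total: 5 steps. Longest linear sequence: 4 steps (steps 2, 3, 4, 5).

**Steps most likely to fail**

Step 4. The donor-stabilised cyclobutenone may open only slowly, so that the ynol ether 9 is lost by thermal retro-ene fragmentation or reacts at its silyl enol ether before it is captured by the vinylketene. Fallback: the filicinic ring is reached by dearomatisation instead of annulation. Compound 16 would be C-methylated twice at one ring carbon (MeI, NaOMe, MeOH, 0 °C to rt), passing through 2,4,6-trihydroxy-3-methylbutyrophenone F1, to give 14 directly. This sets out from 16 and rejoins the route at 14.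

Step 5. Methylene transfer may scramble through retro-Mannich exchange (giving the symmetrical methylene-bridged dimer of 14), or the second alkylation of the central ring may stay incomplete. Fallback: the polarity of the coupling is inverted. Compound 16 would be treated with 15 (2 equiv, NaOAc, MeCN) to give the bis-Mannich base 3,5-bis[(dimethylamino)methyl]-2,4,6-trihydroxybutyrophenone F2. On heating with 14 (2 equiv) this should lose dimethylamine to form ortho-quinone methides on the central ring, which C4 of 14 traps as the nucleophile. This sets out from 16 and rejoins at 20.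

Step 3. Enolisation of the push–pull ynone 7 may be overrun by conjugate addition of the amide base at the ethoxy-bearing alkyne carbon or by decomposition of 7. Fallback: the masked acyl group is given up and the butyryl group is attached after ring construction. Compound 4 would be heated with the parent alkyne 2 (toluene, 80 °C), and the same annulation should give 3,5-diethoxy-6,6-dimethylcyclohexa-2,4-dien-1-one F3. Aqueous HCl would hydrolyse it to filicinic acid F4, whose two ring CH positions are equivalent. Friedel–Crafts C-acylation with butyryl chloride and AlCl3 in nitrobenzene would then give 14. This sets out from 4 and 2 and rejoins at 14.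

**Further compounds**

F1 | step 4 | 2,4,6-trihydroxy-3-methylbutyrophenone | CCCC(=O)c1c(O)cc(O)c(C)c1O
F2 | step 5 | 3,5-bis[(dimethylamino)methyl]-2,4,6-trihydroxybutyrophenone | CCCC(=O)c1c(O)c(CN(C)C)c(O)c(CN(C)C)c1O
F3 | step 3 | 3,5-diethoxy-6,6-dimethylcyclohexa-2,4-dien-1-one | CCOC1=CC(OCC)=CC(=O)C1(C)C
F4 | step 3 | filicinic acid (3,5-dihydroxy-6,6-dimethylcyclohexa-2,4-dien-1-one) | CC1(C)C(O)=CC(O)=CC1=O
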